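The earlier runs and the new flask are simulated from invented constants; the scatter is artificial.

Alder, with second end groups fed over 80 s, is the flask to bracket; maple repeats delta's charge, and delta's reading at 120 s stands at 66.1 %.

| flask | first end groups | second end groups | remark | time |
|---|---|---|---|---|
| delta | 0.050 M | 0.90 equiv | run made earlier |  |
| zeta | 0.050 M | 0.45 equiv | run made earlier |  |
| eta | 0.050 M | 1.8 equiv | run made earlier |  |
| epsilon | 0.025 M | 0.90 equiv | run made earlier |  |
| alder | 0.050 M | 0.900 equiv (fed, over 80 s) | all else is in the flask from the start; the feed brings no volume worth counting | 2.0 min |
| ash | 0.050 M (fed, over 8.0 s) | 0.900 equiv | all else is in the flask from the start; the feed brings no volume worth counting | 2.0 min |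
| maple | 0.050 M | 0.900 equiv | everything together at the start | 2.0 min |
| birch | 0.050 M (fed, over 80 s) | 0.900 equiv | all else is in the flask from the start; the feed brings no volume worth counting | 2.0 min |
| elm | 0.050 M (in portions, 4, over 80 s) | 0.900 equiv | first portion at the start, last at 80 s | 2.0 min |

- delta (time / s: links / %): 10.0: 73.8; 20.0: 72.8; 30.0: 72.5; 60.0: 69.7; 120: 66.1
- zeta (time / min: links / %): 0.200: 36.3; 0.333: 34.7; 0.667: 32.2; 1.33: 27.1; 2.50: 21.6
- eta (time / min: links / %): 0.200: 89.9; 0.333: 90.3; 0.667: 89.8; 1.33: 90.5; 2.50: 90.4
- epsilon (time / min: links / %): 0.500: 69.1; 1.00: 67.8; 1.33: 66.8; 2.00: 64.6; 2.50: 63.2

(standard deviation of a reading: 0.3 percentage points)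

- percent here means first end groups units held: one side product counts as two
- what was read earlier has a scatter of 0.3 percentage points, one standard deviation
- steps that have been proposed: first end groups + second end groups -> links; second end groups -> decomposed reagent; first end groups + links -> side product; links <-> isomer of the product

- the best flask by amount of links, in percent of the first end groups charged; "all alike" if 1.5 percentage points covers them all (alder / ash / maple / birch / elm / all alike)
- amount of links at the end, in percent of the first end groups charged, alder
- amount of links at the end, in percent of the first end groups charged, ash
- amount of links at the end, in percent of the first end groups charged, maple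
- amount of links at the end, in percent of the first end groups charged, birch
- amount of links at the end, in percent of the first end groups charged, elm

Eta, with excess reagent, holds 90.4 % as links; taking the rest as isomer of the product gives an isomer-to-links ratio of 0.106. Extrapolated to zero time, as if coupling took no time, delta's first readings give 74.8 % links, so we read that about 82.7 % of the first end groups coupled. Now divide the coupling rate by the decomposition rate: second end groups and time drop out, leaving first end groups over a constant. That constant is the split concentration, the level of first end groups at which second end groups go equally to coupling and to decomposition, a selectivity factor in molar units. Integrated, with the side product ignored, reagent spent equals amount coupled plus split concentration times the logarithm of first end groups charged over first end groups left, so we read from delta about 0.00207 M.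

Feed speed of the reagent does not enter that ratio, so we set alder's ceiling at 74.8 %. Then comes the loss to side product, and again a ratio removes its constant. We call exposure the time integral of first end groups times links, take first end groups falling straight and links rising straight during alder's feed, and compare alder's exposure with delta's. With first end groups held at delta's level after coupling, we reckon alder's exposure at 1.20 times delta's, more than delta's, so we tighten the ceiling to delta's reading of 66.1 %. Against our reckoned final first end groups in delta, 7.63 %, the ratio becomes 2.71, which puts our floor at 51.2 %. Our own figure is 64.4 %. Counting none as coupled, the feed of first end groups reaches our split concentration after 3.30 s in birch and after 0.330 s in ash.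

The forecast names maple: alder 64 %, inside our bracket, ash 45 %, maple 66 %, birch 13 %, elm 17 %. Of the decomposition it says “I assume ~0.15 s⁻¹”.

The flasks give maple first: maple 66.8 %, alder 63.1 %, inside the bracket, elm 14.9 %, ash 12.3 %, birch 2.34 %.

    first end groups + second end groups → links (k = 429 M⁻¹ s⁻¹)
    second end groups → decomposed reagent (k = 0.768 s⁻¹)
    first end groups + links → side product (k = 0.196 M⁻¹ s⁻¹)
    links ⇌ isomer of the product (K = 0.111, k = 0.126 s⁻¹)

The forecast assumed 0.15 per second for the decomposition; the constant is 0.768 s⁻¹, which gives second end groups a half-life by that step alone of 0.90 s in maple, longer than the 0.330 s reckoned for ash and shorter than the 3.30 s reckoned for birch. For the neighbour, maple with 0.360 equiv of second end groups, we count the whole reagent charge as coupled, and the same logarithm then gives about 9.22 × 10⁻⁴ M decomposed. That flask ends with 17.0 % links and 7.57 × 10⁻⁴ M of decomposed reagent.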